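The retrosynthesis cuts, in this order: the C8–O acyl bond of the side-chain ester, the exocyclic C11=C13 bond, the ring alkene C1=C10 (ring-closing metathesis), and the lactone bond O–C6 (the ring oxygen is taken out again, a Baeyer–Villiger retron). It then moves the epoxide back from C4–C5 to C4–C15 (Payne retron) and cuts C5–C6 (aldol) and C8–C9 (methallylation).
Feature that allows the key event: the five-membered lactone ring O–C6–C7–C11–C12 is the four-carbon ring C6–C7–C11–C12 of a cyclobutanone plus one oxygen atom. C6 is the more substituted α-carbon, so oxygen insertion falls between C12 and C6 and keeps the C6 configuration; a purchasable 3-oxocyclobutanecarboxylate already holds C6, C7, C8, C11 and C12.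
Second feature: the row C6–O / C5–O–C4 / C15–OH is what an anti aldol of that ketone with a 2-substituted glycidal gives after migration of the epoxide.
Forward order: cyclobutane ring (bought) → aldol joins the two fragments at C5–C6 → four-to-five ring expansion gives the lactone → epoxide migrates into C4–C5 → ten-membered carbocycle by metathesis → α-methylene group, C8 ester, desilylation.
Stereochemistry: C8 comes from a Keck methallylation and C4 from a Sharpless epoxidation (inverted once in the Payne step). C5, C6 and C7 come together from one catalyst-controlled desymmetrising aldol, and C6 is carried over with retention in the migration. Z-C1=C10 comes from ring strain in the metathesis and the E side chain from a stabilised Wittig reaction.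
Key step: step 9

Remark: germacrane numbering is used (C12 lactone carbonyl, C6 lactone carbinol carbon, C13 exocyclic methylene, C14 methyl on C10, C15 hydroxymethyl on C4). The ring alkene is taken as drawn, with C2 and C9 cis (Z).

Step 1
Reactants: 1 methyl 3,3-dimethoxycyclobutane-1-carboxylate
Product: 2 3,3-dimethoxycyclobutane-1-carbaldehyde
Conditions: iBu2AlH (1.05 equiv), CH2Cl2, −78 °C; aq potassium sodium tartrate
Reagents that add atoms: none
Why: Partial ester reduction with iBu2AlH at low temperature stops at the aluminium hemiacetal, which should release the aldehyde (C8) only on work-up, while the ketal that masks C12 is inert to hydride.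

Step 2
Reactants: 2 3,3-dimethoxycyclobutane-1-carbaldehyde; 3 tributyl(2-methylallyl)stannane
Product: 4 (1R)-1-(3,3-dimethoxycyclobutyl)-3-methylbut-3-en-1-ol
Conditions: (R)-BINOL (20 mol %), Ti(OiPr)4 (10 mol %), 4 Å molecular sieves, CH2Cl2, −20 °C; aq NaHCO3
Reagents that add atoms: none
Why: In this Keck asymmetric methallylation the BINOL–titanium Lewis acid differentiates the aldehyde faces, so the (R)-ligand should give the (R)-carbinol (C8) and bring in C9, C10, C14 and the metathesis handle.

Step 3
Reactants: 4 (1R)-1-(3,3-dimethoxycyclobutyl)-3-methylbut-3-en-1-ol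
Product: 5 (1R)-1-(3,3-dimethoxycyclobutyl)-3-methylbut-3-en-1-yl 4-methoxybenzyl ether
Conditions: NaH, 4-MeOC6H4CH2Cl, Bu4NI (cat.), THF–DMF, 0 °C to rt
Reagents that add atoms: 4-methoxybenzyl chloride, COc1ccc(CCl)cc1
Why: Williamson etherification under basic conditions leaves the ketal untouched and puts on O8 a group that survives acid, peroxide, hydride base and amide base and is removed oxidatively later.

Step 4
Reactants: 5 (1R)-1-(3,3-dimethoxycyclobutyl)-3-methylbut-3-en-1-yl 4-methoxybenzyl ether
Product: 6 3-{(1R)-1-[(4-methoxybenzyl)oxy]-3-methylbut-3-en-1-yl}cyclobutan-1-one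
Conditions: 1 M aq HCl, THF, rt
Reagents that add atoms: water, O
Why: Acid-catalysed ketal hydrolysis frees the cyclobutanone (C12=O); the benzyl-type ether and the 1,1-disubstituted alkene should tolerate dilute acid, and C7 is not yet stereogenic.

Step 5
Reactants: 7 prop-2-yn-1-ol; 8 but-3-en-1-ylmagnesium bromide
Product: 9 2-methylidenehex-5-en-1-ol
Conditions: 8 (2.5 equiv), CuI (10 mol %), Et2O–THF, 0 °C to rt; aq NH4Cl
Reagents that add atoms: none
Why: In this copper-catalysed, alkoxide-directed anti-carbomagnesiation of propargyl alcohol the alkyl group goes to the inner alkyne carbon (C4), and the chelated vinylmagnesium is protonated on work-up to give the 2-substituted allylic alcohol (C1–C5, C15).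

Step 6
Reactants: 9 2-methylidenehex-5-en-1-ol
Product: 10 [(2S)-2-(but-3-en-1-yl)oxiran-2-yl]methanol
Conditions: Ti(OiPr)4 (10 mol %), L-(+)-diethyl tartrate (12 mol %), tBuOOH, 4 Å molecular sieves, CH2Cl2, −20 °C
Reagents that add atoms: tert-butyl hydroperoxide, CC(C)(C)OO
Why: In the Sharpless asymmetric epoxidation only the alkene of the titanium-bound allylic alcohol is oxidised, and L-(+)-tartrate should deliver oxygen to the face that gives (S)-10, which sets C4.

Step 7
Reactants: 10 [(2S)-2-(but-3-en-1-yl)oxiran-2-yl]methanol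
Product: 11 (2R)-2-(but-3-en-1-yl)oxirane-2-carbaldehyde
Conditions: TEMPO (10 mol %), PhI(OAc)2, CH2Cl2, rt
Reagents that add atoms: none
Why: Oxoammonium-mediated oxidation of the primary alcohol stops at the aldehyde, leaves epoxide and alkene alone, and cannot epimerise the fully substituted α-carbon C4 (the descriptor changes only through CIP priorities).

Step 8
Reactants: 6 3-{(1R)-1-[(4-methoxybenzyl)oxy]-3-methylbut-3-en-1-yl}cyclobutan-1-one; 11 (2R)-2-(but-3-en-1-yl)oxirane-2-carbaldehyde
Product: 12 (2S,3S)-2-{(R)-[(2R)-2-(but-3-en-1-yl)oxiran-2-yl](hydroxy)methyl}-3-{(1R)-1-[(4-methoxybenzyl)oxy]-3-methylbut-3-en-1-yl}cyclobutan-1-one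
Conditions: (S)-N-(phenylsulfonyl)pyrrolidine-2-carboxamide (20 mol %), 11 (1.5 equiv), CH2Cl2, rt
Reagents that add atoms: none
Why: In this enamine-catalysed direct aldol that desymmetrises a 3-substituted cyclobutanone, the (S)-catalyst should fix C6 (S) and C5 (R) through its hydrogen-bonded anti transition state, attack trans to the C7 substituent picks one of the two α-CH2 groups and so fixes C7, the aldehyde cannot enolise, and its Felkin–Anh/Cornforth preference (approach past the epoxide CH2) is matched.

Step 9
Reactants: 12 aldol adduct (2-substituted 3-substituted cyclobutanone)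
Product: 14 (4R,5S)-5-{(R)-[(2R)-2-(but-3-en-1-yl)oxiran-2-yl](hydroxy)methyl}-4-{(1R)-1-[(4-methoxybenzyl)oxy]-3-methylbut-3-en-1-yl}dihydrofuran-2(3H)-one, via Criegee perhydrate 13 (not isolated)
Conditions: 30 % aq H2O2 (3 equiv), LiOH (0.3 equiv), THF–H2O, 0 °C, short contact; aq Na2S2O3
Reagents that add atoms: hydrogen peroxide, OO
Why: Hydroperoxide anion adds to the strained C12 carbonyl to give perhydrate 13, in which the C12–C6 σ bond, antiperiplanar to the O–O bond, shifts to the inner peroxide oxygen as hydroxide leaves and so makes the O–C6 bond; this is the Baeyer–Villiger oxidation of a cyclobutanone, the classical γ-butyrolactone annulation. The lactone ring O–C6–C7–C11–C12 is closed by this 1,2-shift, that is by four-to-five ring expansion with insertion of one oxygen atom, not by an exo or endo cyclisation. No stereocentre is created: C6 migrates with retention, so the configuration set as a C–C bond in the aldol becomes the C6–O configuration, and C4, C5, C7 and C8 are untouched. Regioselectivity (C6, not C11) is needed and follows from the higher migratory aptitude of the secondary carbon C6 over the primary C11H2. Chemoselectivity against two alkenes, the epoxide and the benzyl ether is needed and comes from ring strain, since the cyclobutanone takes up the nucleophilic oxidant at 0 °C and this oxidant, unlike a peracid, leaves unactivated alkenes and epoxides alone. Base is kept catalytic (hydroxide is regenerated in the shift) and contact short, so that retro-aldol cleavage, lactone hydrolysis and premature epoxide migration should not start.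

Step 10
Reactants: 14 hydroxy lactone with the C4–C15 epoxide
Product: 16 (4R,5S)-5-[(2R,3S)-3-(but-3-en-1-yl)-3-{[(tert-butyldimethylsilyl)oxy]methyl}oxiran-2-yl]-4-{(1R)-1-[(4-methoxybenzyl)oxy]-3-methylbut-3-en-1-yl}dihydrofuran-2(3H)-one, via epoxy alcohol 15 (not isolated)
Conditions: NaH (1.1 equiv), THF, 0 °C to rt; then tBuMe2SiCl, 0 °C
Reagents that add atoms: tert-butyldimethylsilyl chloride, CC(C)(C)[Si](C)(C)Cl
Why: In the Payne rearrangement the O5 alkoxide attacks C4 from the rear of the C4–O bond (3-exo-tet, inversion at C4, C5 untouched), which places C3 and C6 trans on the new epoxide; the equilibrium favours the trisubstituted epoxide and the primary alkoxide, and the silyl chloride traps this least hindered alkoxide.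

Step 11
Reactants: 16 silyl-protected epoxy lactone diene
Product: 17 (1(10)Z,4S,5R,6S,7R,8R)-15-(tert-butyldimethylsilyloxy)-4,5-epoxy-8-(4-methoxybenzyloxy)germacr-1(10)-en-12,6-olide
Conditions: second-generation Hoveyda–Grubbs catalyst (10 mol %), 1,4-benzoquinone (20 mol %), toluene (1 mM), 80 °C, argon sparge
Reagents that add atoms: none
Why: Ring-closing metathesis of a monosubstituted with a 1,1-disubstituted alkene at high dilution has precedent for ten-membered germacranolide carbocycles; the cis (Z) trisubstituted alkene is the less strained isomer and should be collected under reversible conditions, and no acrylate is present yet to divert the catalyst.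

Step 12
Reactants: 17 ten-membered lactone
Product: 18 11-[(dimethylamino)methyl] derivative of 17 (C11 epimers)
Conditions: LiN(iPr)2 (1.2 equiv), THF, −78 °C; then CH2=NMe2+ I−, −78 °C to rt
Reagents that add atoms: N,N-dimethylmethyleneiminium iodide (Eschenmoser's salt), C=[N+](C)C.[I-]
Why: In this Mannich reaction of the lactone enolate C11H2 is the only acidic position, ethers and epoxide are inert at −78 °C, and the new C11 centre is lost in the next step.

Step 13
Reactants: 18 11-[(dimethylamino)methyl] lactone
Product: 20 (1(10)Z,4S,5R,6S,7R,8R)-15-(tert-butyldimethylsilyloxy)-4,5-epoxy-8-(4-methoxybenzyloxy)germacra-1(10),11(13)-dien-12,6-olide, via ammonium iodide 19 (not isolated)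
Conditions: MeI, CH2Cl2–MeOH, rt; then aq NaHCO3, CH2Cl2, rt
Reagents that add atoms: iodomethane, CI (its methyl group enters 19 and leaves again with the amine)
Why: Exhaustive methylation followed by E1cB elimination of trimethylamine is the standard end of the Eschenmoser α-methylenation and needs only bicarbonate, which should spare epoxide and lactone.

Step 14
Reactants: 20 α-methylene lactone with O8 benzyl-type ether
Product: 21 (1(10)Z,4S,5R,6S,7R,8R)-15-(tert-butyldimethylsilyloxy)-4,5-epoxy-8-hydroxygermacra-1(10),11(13)-dien-12,6-olide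
Conditions: DDQ, CH2Cl2–pH 7 phosphate buffer, 0 °C
Reagents that add atoms: none
Why: Oxidative cleavage of the 4-methoxybenzyl ether by hydride abstraction at the electron-rich benzylic position is orthogonal to the silyl ether, the epoxide and the electron-poor methylene lactone.

Step 15
Reactants: 22 (tert-butyldimethylsilyloxy)acetaldehyde; 23 ethyl 2-(triphenylphosphoranylidene)propanoate
Product: 24 ethyl (E)-4-(tert-butyldimethylsilyloxy)-2-methylbut-2-enoate
Conditions: CH2Cl2, rt
Reagents that add atoms: none
Why: The Wittig reaction of a stabilised, α-branched ylide should give the (E)-trisubstituted enoate (tiglate geometry) under thermodynamic control of oxaphosphetane formation.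

Step 16
Reactants: 24 ethyl (E)-4-(tert-butyldimethylsilyloxy)-2-methylbut-2-enoate
Product: 25 (E)-4-(tert-butyldimethylsilyloxy)-2-methylbut-2-enoic acid
Conditions: LiOH, THF–MeOH–H2O, rt; then 1 M HCl to pH 4, 0 °C
Reagents that add atoms: lithium hydroxide, [Li+].[OH-]
Why: Saponification of the ethyl ester leaves the primary silyl ether and the alkene geometry intact if acidification is brief and cold.

Step 17
Reactants: 21 C8 alcohol; 25 (E)-4-(tert-butyldimethylsilyloxy)-2-methylbut-2-enoic acid
Product: 26 (1(10)Z,4S,5R,6S,7R,8R)-15-(tert-butyldimethylsilyloxy)-8-[(E)-4-(tert-butyldimethylsilyloxy)-2-methylbut-2-enoyloxy]-4,5-epoxygermacra-1(10),11(13)-dien-12,6-olide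
Conditions: DCC, DMAP (cat.), CH2Cl2, 0 °C to rt
Reagents that add atoms: none
Why: In the Steglich esterification O8 is the only free hydroxyl group, the C8 configuration is kept because only the acyl–O bond is formed, and the (E)-enoate is the stable isomer so DMAP cannot scramble it.

Step 18
Reactants: 26 bis-silyl ether
Product: 27 (1(10)Z,4S,5R,6S,7R,8R)-4,5-epoxy-15-hydroxy-8-[(E)-4-hydroxy-2-methylbut-2-enoyloxy]germacra-1(10),11(13)-dien-12,6-olide (CNP0187639.2)
Conditions: Et3N·3HF, THF, rt
Reagents that add atoms: none
Why: Fluoride-driven cleavage of both primary silyl ethers in a weakly acidic, non-basic medium should avoid back-migration of the epoxide, conjugate addition to the methylene lactone and ester migration.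

Compound list
1 | methyl 3,3-dimethoxycyclobutane-1-carboxylate | COC(=O)C1CC(OC)(OC)C1 | starting material
2 | 3,3-dimethoxycyclobutane-1-carbaldehyde | O=CC1CC(OC)(OC)C1 | intermediate
3 | tributyl(2-methylallyl)stannane | C=C(C)C[Sn](CCCC)(CCCC)CCCC | starting material
4 | (1R)-1-(3,3-dimethoxycyclobutyl)-3-methylbut-3-en-1-ol | COC1(OC)CC(C1)[C@H](O)CC(C)=C | intermediate
5 | (1R)-1-(3,3-dimethoxycyclobutyl)-3-methylbut-3-en-1-yl 4-methoxybenzyl ether | COC1(OC)CC(C1)[C@H](OCc2ccc(OC)cc2)CC(C)=C | intermediate
6 | 3-{(1R)-1-[(4-methoxybenzyl)oxy]-3-methylbut-3-en-1-yl}cyclobutan-1-one | O=C1CC(C1)[C@H](OCc2ccc(OC)cc2)CC(C)=C | intermediate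
7 | prop-2-yn-1-ol | C#CCO | starting material
8 | but-3-en-1-ylmagnesium bromide | C=CCC[Mg]Br | starting material
9 | 2-methylidenehex-5-en-1-ol | C=CCCC(=C)CO | intermediate
10 | [(2S)-2-(but-3-en-1-yl)oxiran-2-yl]methanol | C=CCC[C@@]1(CO1)CO | intermediate
11 | (2R)-2-(but-3-en-1-yl)oxirane-2-carbaldehyde | C=CCC[C@@]1(CO1)C=O | intermediate
12 | aldol adduct, (2S,3S)-cyclobutanone with (5R)-carbinol and (4R)-spiro-type C4–C15 epoxide | C=CCC[C@@]1(CO1)[C@H](O)[C@H]2C(=O)C[C@@H]2[C@H](OCc3ccc(OC)cc3)CC(C)=C | intermediate
13 | Criegee perhydrate of 12 (1-hydroperoxycyclobutan-1-ol) | C=CCC[C@@]1(CO1)[C@H](O)[C@H]2C(O)(OO)C[C@@H]2[C@H](OCc3ccc(OC)cc3)CC(C)=C | intermediate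
14 | (4R,5S)-γ-lactone with free (5R)-carbinol and C4–C15 epoxide | C=CCC[C@@]1(CO1)[C@H](O)[C@H]2OC(=O)C[C@@H]2[C@H](OCc3ccc(OC)cc3)CC(C)=C | intermediate
15 | γ-lactone with (4S,5R)-C4–C5 epoxide and free C15 hydroxyl | C=CCC[C@@]1(CO)O[C@@H]1[C@H]2OC(=O)C[C@@H]2[C@H](OCc3ccc(OC)cc3)CC(C)=C | intermediate
16 | C15 tert-butyldimethylsilyl ether of 15 | C=CCC[C@@]1(CO[Si](C)(C)C(C)(C)C)O[C@@H]1[C@H]2OC(=O)C[C@@H]2[C@H](OCc3ccc(OC)cc3)CC(C)=C | intermediate
17 | (1(10)Z,4S,5R,6S,7R,8R)-15-(tert-butyldimethylsilyloxy)-4,5-epoxy-8-(4-methoxybenzyloxy)germacr-1(10)-en-12,6-olide | C1C(=O)O[C@H]2[C@H]1[C@H](OCc3ccc(OC)cc3)C/C(C)=C\CC[C@@]1(CO[Si](C)(C)C(C)(C)C)O[C@H]21 | intermediate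
18 | 11-[(dimethylamino)methyl] derivative of 17 (C11 epimers) | CN(C)CC1C(=O)O[C@H]2[C@H]1[C@H](OCc3ccc(OC)cc3)C/C(C)=C\CC[C@@]1(CO[Si](C)(C)C(C)(C)C)O[C@H]21 | intermediate
19 | trimethylammonium iodide from 18 | C[N+](C)(C)CC1C(=O)O[C@H]2[C@H]1[C@H](OCc3ccc(OC)cc3)C/C(C)=C\CC[C@@]1(CO[Si](C)(C)C(C)(C)C)O[C@H]21.[I-] | intermediate
20 | (1(10)Z,4S,5R,6S,7R,8R)-15-(tert-butyldimethylsilyloxy)-4,5-epoxy-8-(4-methoxybenzyloxy)germacra-1(10),11(13)-dien-12,6-olide | C=C1C(=O)O[C@H]2[C@H]1[C@H](OCc3ccc(OC)cc3)C/C(C)=C\CC[C@@]1(CO[Si](C)(C)C(C)(C)C)O[C@H]21 | intermediate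
21 | (1(10)Z,4S,5R,6S,7R,8R)-15-(tert-butyldimethylsilyloxy)-4,5-epoxy-8-hydroxygermacra-1(10),11(13)-dien-12,6-olide | C=C1C(=O)O[C@H]2[C@H]1[C@H](O)C/C(C)=C\CC[C@@]1(CO[Si](C)(C)C(C)(C)C)O[C@H]21 | intermediate
22 | (tert-butyldimethylsilyloxy)acetaldehyde | CC(C)(C)[Si](C)(C)OCC=O | starting material
23 | ethyl 2-(triphenylphosphoranylidene)propanoate | CCOC(=O)C(C)=P(c1ccccc1)(c1ccccc1)c1ccccc1 | starting material
24 | ethyl (E)-4-(tert-butyldimethylsilyloxy)-2-methylbut-2-enoate | CCOC(=O)/C(C)=C/CO[Si](C)(C)C(C)(C)C | intermediate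
25 | (E)-4-(tert-butyldimethylsilyloxy)-2-methylbut-2-enoic acid | OC(=O)/C(C)=C/CO[Si](C)(C)C(C)(C)C | intermediate
26 | bis-silyl ether of the target | C=C1C(=O)O[C@H]2[C@H]1[C@H](OC(=O)/C(C)=C/CO[Si](C)(C)C(C)(C)C)C/C(C)=C\CC[C@@]1(CO[Si](C)(C)C(C)(C)C)O[C@H]21 | intermediate
27 | CNP0187639.2 | C=C1C(=O)O[C@H]2[C@H]1[C@H](OC(=O)/C(C)=C/CO)C/C(C)=C\CC[C@@]1(CO)O[C@H]21 | target

Total step count: 18. Longest linear sequence: 13 steps (1 to 27 through steps 1–4, 8–14, 17 and 18).

Steps most likely to fail

Step 8. Enamine formation from the strained ketone and addition to the neopentyl-type aldehyde may be too slow, or the two α-methylene groups may be poorly told apart. The fallback replaces catalysis by a stoichiometric chiral base and a preformed enolate.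
- It sets out from 6. Enantiotopos-selective deprotonation uses lithium bis(1-phenylethyl)amide (the antipode to be chosen by trial) in the presence of Me3SiCl at −100 °C and should give the trimethylsilyl enol ether F1.
- MeLi then regenerates the lithium enolate, which is added to 11 at −78 °C through a closed Zimmerman–Traxler transition state (ring-locked E-enolate, hence anti aldol, trans to the C7 substituent, Felkin–Anh face of 11).
- The fallback comes back to the route at 12.

Step 11. Oligomerisation, or closure to an E/Z mixture, may take over because the trans-epoxide already sits in the ring path and holds the two alkenes apart. The fallback closes the ten-membered ring before the epoxide is moved into it.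
- It sets out from 12. The same ruthenium catalyst in dilute CH2Cl2 at 40 °C should give the bicyclo[8.2.0] hydroxy ketone F2, whose ring path runs through the flexible carbinol C5 and the spiro-epoxide carbon C4.
- Alkaline H2O2 as in step 9 then inserts the oxygen to give the macrocyclic hydroxy lactone F3.
- NaH followed by tBuMe2SiCl as in step 10 moves the epoxide into the ring, and the fallback comes back at 17.

Step 10. The O5 alkoxide may attack the neighbouring lactone carbonyl (acyl migration to O5 or lactone opening) faster than it opens the epoxide. The fallback masks the carbonyl as its enolate during the migration.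
- It sets out from 14. KN(SiMe3)2 (2.2 equiv) at −78 °C makes the lactone enolate and the O5 alkoxide together, and warming lets the epoxide migrate.
- Excess tBuMe2SiCl then gives the ketene silyl acetal F4.
- The enol silyl group of F4 is hydrolysed on work-up with dilute citric acid, and the fallback comes back at 16.

Further compounds
F1 | step 8 | trimethylsilyl enol ether of 6 (C12=C6 enol, C7 configured as in 12) | C[Si](C)(C)OC1=C[C@H](C1)[C@H](OCc2ccc(OC)cc2)CC(C)=C
F2 | step 11 | bicyclo[8.2.0] hydroxy ketone (Z ring alkene, spiro C4–C15 epoxide, C5 hydroxyl) | C1C(=O)[C@H]2[C@H]1[C@H](OCc3ccc(OC)cc3)C/C(C)=C\CC[C@@]4(CO4)[C@@H]2O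
F3 | step 11 | macrocyclic hydroxy lactone (Z ring alkene, spiro C4–C15 epoxide, C5 hydroxyl) | C1C(=O)O[C@H]2[C@H]1[C@H](OCc3ccc(OC)cc3)C/C(C)=C\CC[C@@]4(CO4)[C@@H]2O
F4 | step 10 | ketene tert-butyldimethylsilyl acetal of 16 | C=CCC[C@@]1(CO[Si](C)(C)C(C)(C)C)O[C@@H]1[C@H]2OC(O[Si](C)(C)C(C)(C)C)=C[C@@H]2[C@H](OCc3ccc(OC)cc3)CC(C)=C
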